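**Retrosynthetic overview** (chromene numbering of the bicyclic core)
1. 19 ⇐ 18 (ester hydrolysis) ⇐ 16: C2–vinyl bond by axial vinylation of the bicyclic 2-methyl oxocarbenium ion.
2. 16 ⇐ 14: pyran closed last, C8a–O bond by tethered alkoxymercuration of an exocyclic alkene; 14 ⇐ 13 by methylenation.
3. 13 ⇐ 10 + but-3-en-2-one: C4a–C4 bond by axial Mukaiyama–Michael addition of a regiodefined enol silane.
4. 10 ⇐ 6: key one-carbon ring expansion (cyclopentanone → cyclohexanone enolate) by 1,2-shift of the quaternary carbon onto a β-oxido carbenoid made from CH2Br2.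
5. 6 ⇐ 2-methylcyclopent-2-enone + isobutyrate ketene acetal + bromoacetate; ring order: purchased five-membered ring → six-membered carbocycle (ring expansion) → tetrahydropyran.

Assumption: the (S)-catalyst in step 2 is taken to give the (1R) adduct by analogy with the unsubstituted enones; if the sense is opposite, the mirror-image catalyst is used.

Step 1
Reactants: 1 methyl 2-methylpropanoate
Product: 2 1-methoxy-2-methyl-1-(trimethylsilyloxy)prop-1-ene
Conditions: LDA, THF, −78 °C; TMSCl, −78 °C to rt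
Reagents that add atoms: chlorotrimethylsilane C[Si](C)(C)Cl
Why: Kinetic ester enolisation followed by O-silylation (silyl ketene acetal formation) is standard for α,α-disubstituted esters and creates no stereocentre.

Step 2
Reactants: 2 1-methoxy-2-methyl-1-(trimethylsilyloxy)prop-1-ene, 3 2-methylcyclopent-2-en-1-one, 4 methyl bromoacetate
Product: 6 methyl 2-[(1R,2S)-2-(2-methoxy-2-oxoethyl)-2-methyl-3-oxocyclopentyl]-2-methylpropanoate, via enol silane 5 (not isolated)
Conditions: (S)-o-tolyl oxazaborolidinium triflimide (10 mol%), Ph3PO (25 mol%), toluene, −40 °C; then TBAT, THF, −78 to 0 °C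
Reagents that add atoms: none
Why: Proposed new method: the chiral oxazaborolidinium Lewis acid binds the enone carbonyl and shields one face of the β-carbon, so the silyl ketene acetal adds enantioselectively (CH–CMe2CO2Me centre set as R) with silyl transfer to the tetrasubstituted enol silane, whose fluoride-released enolate is then alkylated anti to the bulky new β-substituent to set the quaternary centre (CH2CO2Me trans to CMe2CO2Me); the closest known reactions are the oxazaborolidinium-catalysed Mukaiyama–Michael addition of this same ketene acetal to unsubstituted cyclopentenone and cyclohexenone and the fluoride-mediated alkylation of enol silanes, the new elements being the α-methyl enone and the one-pot trapping.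

Step 3
Reactants: 6 methyl 2-[(1R,2S)-2-(2-methoxy-2-oxoethyl)-2-methyl-3-oxocyclopentyl]-2-methylpropanoate, 7 dibromomethane
Product: 10 methyl 2-[(1R,2S)-2-(2-methoxy-2-oxoethyl)-2-methyl-4-(trimethylsilyloxy)cyclohex-3-en-1-yl]-2-methylpropanoate, via dibromomethyl alkoxide 8 (not isolated), via lithium enolate 9 (not isolated)
Conditions: LiTMP, THF, −78 °C; n-BuLi, −100 to −30 °C; TMSCl, Et3N, −78 °C to rt
Reagents that add atoms: chlorotrimethylsilane C[Si](C)(C)Cl
Why: β-Oxido carbenoid ring expansion (Nozaki–Yamamoto type): Br/Li exchange on the dibromomethyl carbinolate gives a carbenoid to which the more substituted, electron-richer quaternary α-carbon migrates with retention, giving the six-membered lithium enolate regiospecifically on the side of the inserted carbon, which is trapped as its enol silane without creating a new stereocentre.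

Step 4
Reactants: 10 methyl 2-[(1R,2S)-2-(2-methoxy-2-oxoethyl)-2-methyl-4-(trimethylsilyloxy)cyclohex-3-en-1-yl]-2-methylpropanoate, 11 but-3-en-2-one
Product: 13 methyl 2-[(1R,2S,3S)-3-(3,3-dimethoxybutyl)-2-(2-methoxy-2-oxoethyl)-2-methyl-4-oxocyclohexyl]-2-methylpropanoate, via enol silane 12 (not isolated)
Conditions: Tf2NH (3 mol%), CH2Cl2, −78 °C; then MeOH (1 equiv), MeOSiMe3 (2.2 equiv), −78 to −40 °C; Et3N
Reagents that add atoms: methanol CO; methoxytrimethylsilane CO[Si](C)(C)C
Why: Silyl-triflimide-catalysed Mukaiyama–Michael addition takes place at the enol silane carbon by axial attack anti to the axial methyl on the neighbouring quaternary carbon (new side chain cis to CH2CO2Me, ring H cis to that methyl), and Noyori-type ketalisation under cold aprotic conditions then masks only the unhindered methyl ketone without epimerising the new α-centre.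

Step 5
Reactants: 13 methyl 2-[(1R,2S,3S)-3-(3,3-dimethoxybutyl)-2-(2-methoxy-2-oxoethyl)-2-methyl-4-oxocyclohexyl]-2-methylpropanoate, 7 dibromomethane
Product: 14 methyl 2-[(1R,2R,3R)-3-(3,3-dimethoxybutyl)-2-(2-methoxy-2-oxoethyl)-2-methyl-4-methylidenecyclohexyl]-2-methylpropanoate
Conditions: Zn, TiCl4, THF/CH2Cl2, 0 °C to rt (pre-aged Lombardo reagent)
Reagents that add atoms: none
Why: Lombardo methylenation is non-basic, so the hindered, epimerisable ketone becomes the exocyclic alkene while the α-stereocentre, both esters and the ketal are left alone.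

Step 6
Reactants: 14 methyl 2-[(1R,2R,3R)-3-(3,3-dimethoxybutyl)-2-(2-methoxy-2-oxoethyl)-2-methyl-4-methylidenecyclohexyl]-2-methylpropanoate
Product: 16 methyl 2-[(2R,4aS,5S,6R,8aR)-2-methoxy-5-(2-methoxy-2-oxoethyl)-2,5,8a-trimethyloctahydro-2H-chromen-6-yl]-2-methylpropanoate, via organomercurial 15 (not isolated)
Conditions: Hg(OCOCF3)2, CaCO3, CH2Cl2, −20 °C; then NaBH4, aq. NaOH, 0 °C
Reagents that add atoms: none
Why: Intramolecular Markovnikov alkoxymercuration–demercuration: the ketal oxygen on the axial side chain can reach the mercurinium carbon only from its own face, so the new tertiary C–O bond is cis to the side chain (cis ring fusion, 8a-methyl cis to the 4a-H), the oxonium loses methyl to trifluoroacetate, no free cation is formed that could scramble the adjacent centre, and the anomeric methoxy (erased in step 7) sits axial.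

Step 7
Reactants: 16 methyl 2-[(2R,4aS,5S,6R,8aR)-2-methoxy-5-(2-methoxy-2-oxoethyl)-2,5,8a-trimethyloctahydro-2H-chromen-6-yl]-2-methylpropanoate, 17 potassium vinyltrifluoroborate
Product: 18 methyl 2-[(2R,4aS,5S,6R,8aR)-2-ethenyl-5-(2-methoxy-2-oxoethyl)-2,5,8a-trimethyloctahydro-2H-chromen-6-yl]-2-methylpropanoate
Conditions: BF3·OEt2, MeCN/CH2Cl2, −40 to 0 °C
Reagents that add atoms: none
Why: Lewis-acid ionisation gives the cyclic 2-methyl oxocarbenium ion and the alkenyl trifluoroborate adds along the axial, chair-like trajectory, so vinyl ends axial and the C2 methyl equatorial and cis to the 8a-methyl, i.e. 2R (oxocarbenium C-alkenylation with an organotrifluoroborate).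

Step 8
Reactants: 18 methyl 2-[(2R,4aS,5S,6R,8aR)-2-ethenyl-5-(2-methoxy-2-oxoethyl)-2,5,8a-trimethyloctahydro-2H-chromen-6-yl]-2-methylpropanoate
Product: 19 2-[(2R,4aS,5S,6R,8aR)-5-(carboxymethyl)-2-ethenyl-2,5,8a-trimethyloctahydro-2H-chromen-6-yl]-2-methylpropanoic acid
Conditions: KOH, DMSO/H2O, 100 °C; then cold 1 M HCl to pH 3
Reagents that add atoms: potassium hydroxide [K+].[OH-]
Why: Saponification of both methyl esters (forcing conditions for the neopentyl-type ester) leaves the base-stable ether, the alkene and all stereocentres untouched, and the cold, mildly acidic work-up avoids ionising the tertiary allylic ether.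

**Compound list**
1 | methyl 2-methylpropanoate | COC(=O)C(C)C | starting material
2 | 1-methoxy-2-methyl-1-(trimethylsilyloxy)prop-1-ene | COC(O[Si](C)(C)C)=C(C)C | intermediate
3 | 2-methylcyclopent-2-en-1-one | CC1=CCCC1=O | starting material
4 | methyl bromoacetate | COC(=O)CBr | starting material
5 | methyl 2-methyl-2-[(1R)-2-methyl-3-(trimethylsilyloxy)cyclopent-2-en-1-yl]propanoate | C[Si](C)(C)OC1=C(C)[C@H](C(C)(C)C(=O)OC)CC1 | intermediate
6 | methyl 2-[(1R,2S)-2-(2-methoxy-2-oxoethyl)-2-methyl-3-oxocyclopentyl]-2-methylpropanoate | O=C1[C@@](C)(CC(=O)OC)[C@H](C(C)(C)C(=O)OC)CC1 | intermediate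
7 | dibromomethane | BrCBr | starting material
8 | lithium (1S,2S,3R)-1-(dibromomethyl)-2-(2-methoxy-2-oxoethyl)-3-(1-methoxy-2-methyl-1-oxopropan-2-yl)-2-methylcyclopentan-1-olate | [Li]O[C@]1(C(Br)Br)[C@@](C)(CC(=O)OC)[C@H](C(C)(C)C(=O)OC)CC1 | intermediate
9 | lithium enolate, methyl 2-[(1R,2S)-4-(lithiooxy)-2-(2-methoxy-2-oxoethyl)-2-methylcyclohex-3-en-1-yl]-2-methylpropanoate | [Li]OC1=C[C@@](C)(CC(=O)OC)[C@H](C(C)(C)C(=O)OC)CC1 | intermediate
10 | methyl 2-[(1R,2S)-2-(2-methoxy-2-oxoethyl)-2-methyl-4-(trimethylsilyloxy)cyclohex-3-en-1-yl]-2-methylpropanoate | C[Si](C)(C)OC1=C[C@@](C)(CC(=O)OC)[C@H](C(C)(C)C(=O)OC)CC1 | intermediate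
11 | but-3-en-2-one | CC(=O)C=C | starting material
12 | methyl 2-[(1R,2S,3S)-2-(2-methoxy-2-oxoethyl)-2-methyl-4-oxo-3-[(2Z)-3-(trimethylsilyloxy)but-2-en-1-yl]cyclohexyl]-2-methylpropanoate | C/C(=C/C[C@@H]1C(=O)CC[C@@H](C(C)(C)C(=O)OC)[C@]1(C)CC(=O)OC)O[Si](C)(C)C | intermediate
13 | methyl 2-[(1R,2S,3S)-3-(3,3-dimethoxybutyl)-2-(2-methoxy-2-oxoethyl)-2-methyl-4-oxocyclohexyl]-2-methylpropanoate | COC(C)(OC)CC[C@@H]1C(=O)CC[C@@H](C(C)(C)C(=O)OC)[C@]1(C)CC(=O)OC | intermediate
14 | methyl 2-[(1R,2R,3R)-3-(3,3-dimethoxybutyl)-2-(2-methoxy-2-oxoethyl)-2-methyl-4-methylidenecyclohexyl]-2-methylpropanoate | COC(C)(OC)CC[C@@H]1C(=C)CC[C@@H](C(C)(C)C(=O)OC)[C@]1(C)CC(=O)OC | intermediate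
15 | [(2R,4aS,5S,6R,8aR)-2-methoxy-6-(1-methoxy-2-methyl-1-oxopropan-2-yl)-5-(2-methoxy-2-oxoethyl)-2,5-dimethyloctahydro-2H-chromen-8a-yl]methylmercury(II) trifluoroacetate | CO[C@@]1(C)CC[C@H]2[C@@](C)(CC(=O)OC)[C@H](C(C)(C)C(=O)OC)CC[C@@]2(C[Hg]OC(=O)C(F)(F)F)O1 | intermediate
16 | methyl 2-[(2R,4aS,5S,6R,8aR)-2-methoxy-5-(2-methoxy-2-oxoethyl)-2,5,8a-trimethyloctahydro-2H-chromen-6-yl]-2-methylpropanoate | CO[C@@]1(C)CC[C@H]2[C@@](C)(CC(=O)OC)[C@H](C(C)(C)C(=O)OC)CC[C@@]2(C)O1 | intermediate
17 | potassium vinyltrifluoroborate | C=C[B-](F)(F)F.[K+] | starting material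
18 | methyl 2-[(2R,4aS,5S,6R,8aR)-2-ethenyl-5-(2-methoxy-2-oxoethyl)-2,5,8a-trimethyloctahydro-2H-chromen-6-yl]-2-methylpropanoate | C=C[C@@]1(C)CC[C@H]2[C@@](C)(CC(=O)OC)[C@H](C(C)(C)C(=O)OC)CC[C@@]2(C)O1 | intermediate
19 | 2-[(2R,4aS,5S,6R,8aR)-5-(carboxymethyl)-2-ethenyl-2,5,8a-trimethyloctahydro-2H-chromen-6-yl]-2-methylpropanoic acid | C=C[C@@]1(C)CC[C@H]2[C@@](C)(CC(=O)O)[C@H](C(C)(C)C(=O)O)CC[C@@]2(C)O1 | target

**Totals and risks**
Total step count: 8. Longest linear sequence: 8 steps (1 → 19).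

Step 2 (the proposed new enantioselective Michael–alkylation) may be slow or poorly selective with the α-methyl enone. The fallback uses known chemistry and sets out from 2, 3 and 4. The same Mukaiyama–Michael addition is run with achiral Tf2NH (silyl triflimide catalysis), giving 5 together with its mirror image, methyl 2-methyl-2-[(1S)-2-methyl-3-(trimethylsilyloxy)cyclopent-2-en-1-yl]propanoate F1. Alkylation with TBAT and 4 as before gives 6 together with its enantiomer, methyl 2-[(1S,2R)-2-(2-methoxy-2-oxoethyl)-2-methyl-3-oxocyclopentyl]-2-methylpropanoate F2. Preparative chiral SFC separates the two, and the route is rejoined at 6.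

Step 3 (ring expansion) may fail through attack of n-BuLi on the methyl esters or poor migration of the quaternary carbon. The fallback sets out from 6. Lithiated chloromethyl p-tolyl sulfoxide (LDA, THF, −78 °C) is added to the ketone to give the isolable adduct methyl 2-[(1R,2S,3S)-3-{chloro[(4-methylphenyl)sulfinyl]methyl}-3-hydroxy-2-(2-methoxy-2-oxoethyl)-2-methylcyclopentyl]-2-methylpropanoate F3, a mixture at the CHCl and sulfur centres. Treatment with t-BuMgCl and then i-PrMgCl (sulfoxide–magnesium exchange, −78 to 0 °C) generates a magnesium β-oxido carbenoid that rearranges to the chloromagnesium enolate, methyl 2-[(1R,2S)-4-[(chloromagnesio)oxy]-2-(2-methoxy-2-oxoethyl)-2-methylcyclohex-3-en-1-yl]-2-methylpropanoate F4. Silylation with TMSCl returns to the route at 10. This answers the ester problem (no alkyllithium meets the esters) but not the migratory-aptitude risk.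

Step 7 (vinylation) may be sluggish or unselective at the fully substituted oxocarbenium carbon, or the Lewis acid may epimerise the product. The fallback sets out from 16. The slimmer (trimethylsilyl)ethynyl group is transferred with dimethyl[(trimethylsilyl)ethynyl]alane (from ethynyltrimethylsilane, n-BuLi, Me2AlCl; CH2Cl2, −40 °C) to give methyl 2-[(2R,4aS,5S,6R,8aR)-5-(2-methoxy-2-oxoethyl)-2,5,8a-trimethyl-2-[(trimethylsilyl)ethynyl]octahydro-2H-chromen-6-yl]-2-methylpropanoate F5. K2CO3/MeOH removes silicon to give methyl 2-[(2R,4aS,5S,6R,8aR)-2-ethynyl-5-(2-methoxy-2-oxoethyl)-2,5,8a-trimethyloctahydro-2H-chromen-6-yl]-2-methylpropanoate F6. Lindlar semihydrogenation (H2, quinoline) then rejoins the route at 18.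

Further compounds
F1 | step 2 | methyl 2-methyl-2-[(1S)-2-methyl-3-(trimethylsilyloxy)cyclopent-2-en-1-yl]propanoate | C[Si](C)(C)OC1=C(C)[C@@H](C(C)(C)C(=O)OC)CC1
F2 | step 2 | methyl 2-[(1S,2R)-2-(2-methoxy-2-oxoethyl)-2-methyl-3-oxocyclopentyl]-2-methylpropanoate | O=C1[C@](C)(CC(=O)OC)[C@@H](C(C)(C)C(=O)OC)CC1
F3 | step 3 | methyl 2-[(1R,2S,3S)-3-{chloro[(4-methylphenyl)sulfinyl]methyl}-3-hydroxy-2-(2-methoxy-2-oxoethyl)-2-methylcyclopentyl]-2-methylpropanoate (mixture at CHCl and S) | O[C@]1(C(Cl)S(=O)c2ccc(C)cc2)[C@@](C)(CC(=O)OC)[C@H](C(C)(C)C(=O)OC)CC1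
F4 | step 3 | methyl 2-[(1R,2S)-4-[(chloromagnesio)oxy]-2-(2-methoxy-2-oxoethyl)-2-methylcyclohex-3-en-1-yl]-2-methylpropanoate | Cl[Mg]OC1=C[C@@](C)(CC(=O)OC)[C@H](C(C)(C)C(=O)OC)CC1
F5 | step 7 | methyl 2-[(2R,4aS,5S,6R,8aR)-5-(2-methoxy-2-oxoethyl)-2,5,8a-trimethyl-2-[(trimethylsilyl)ethynyl]octahydro-2H-chromen-6-yl]-2-methylpropanoate | C[Si](C)(C)C#C[C@@]1(C)CC[C@H]2[C@@](C)(CC(=O)OC)[C@H](C(C)(C)C(=O)OC)CC[C@@]2(C)O1
F6 | step 7 | methyl 2-[(2R,4aS,5S,6R,8aR)-2-ethynyl-5-(2-methoxy-2-oxoethyl)-2,5,8a-trimethyloctahydro-2H-chromen-6-yl]-2-methylpropanoate | C#C[C@@]1(C)CC[C@H]2[C@@](C)(CC(=O)OC)[C@H](C(C)(C)C(=O)OC)CC[C@@]2(C)O1
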